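**Retrosynthetic overview**

1. The strategy rests on ring C, the C5'–C10' cyclohexane of the saturated-lactone half. Its C8' oxygen and the isopropenyl carbon on C5' are cis-1,4 and flank quaternary C10', which is the CO2 bridge of a 2-pyrone cycloadduct. Ring A, the cyclohexane of the butenolide half, has C5 and C10 of the opposite sense and C8 of the same sense, so it is the mirror-image adduct inverted at C8.
2. Ring B (butenolide) is disconnected last, at C7=C11 by intramolecular Horner–Wadsworth–Emmons olefination and at C8–O by esterification.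
3. The C13–C13' bond comes from radical conjugate addition of a phosphonoacetate-derived CH2 radical to the α-methylene lactone, which also sets C11'. Ring D (saturated lactone) is opened at C7'–C11' by a bromoacetal radical cyclisation from the C8' oxygen.
4. Rings C and A both come from the Diels–Alder reaction of 3,5-dibromo-2-pyrone with methacrolein. The lactone carbonyl becomes isopropenyl and the formyl group becomes vinyl, and a lipase resolution gives one enantiomer to each half.
5. Order of ring formation: rings C and A (as the two enantiomers of one racemate), then ring D, then ring B.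

Key step: step 2

Numbering: each half is numbered like an elemanolide. C5 carries isopropenyl, C10 is quaternary, C7 and C8 are the fusion carbons with oxygen on C8, C11 is the lactone α-carbon, C12 the carbonyl and C13 the linker CH2. Primed atoms belong to the saturated-lactone half.

Assumption: the lipase acylates the (1R) enantiomer of alcohol 9, as the size rule for secondary alcohols predicts with the bromovinyl carbon as the large group. If the enzyme prefers the other enantiomer, acetate and free alcohol exchange their roles in the two branches.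

**Route**

Step 1
Reactants: 1 coumalic acid
Product: 2 3,5-dibromo-2H-pyran-2-one
Conditions: NBS (2.5 equiv), LiOAc (cat.), MeCN/H2O, rt
Reagents that add atoms: N-bromosuccinimide, O=C1CCC(=O)N1Br
Why: Hunsdiecker-type bromodecarboxylation at C5 together with electrophilic bromination at C3 is the established one-step entry to this pyrone; no stereocenter is formed.

Step 2
Reactants: 2 3,5-dibromo-2H-pyran-2-one; 3 methacrolein
Product: 4 racemic 4,7-dibromo-5-methyl-3-oxo-2-oxabicyclo[2.2.2]oct-7-ene-5-carbaldehyde with the formyl group syn to the C7=C8 bridge (endo) and the methyl group syn to the lactone bridge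
Conditions: PhMe, 2,6-di-tert-butyl-4-methylphenol (cat.), 100 °C, sealed tube, excess 3; chromatography
Reagents that add atoms: none
Why: Thermal concerted [4+2] cycloaddition in which pyrone C3=C4–C5=C6 is the diene and the C=C bond of the enal the dienophile; the closest known reaction type is the Diels–Alder reaction of 3,5-dibromo-2-pyrone with acrylic dienophiles, which gives bicyclic lactones that keep the CO2 bridge below the temperature of decarboxylation. Ring C is closed by intermolecular suprafacial addition across the diene termini, the CH2 of the enal bonding to pyrone C6 (C8'–C9') and the methyl-bearing carbon to pyrone C3 (C5'–C10'), the orientation known for 3-bromo-2-pyrones with acrylic partners. C5' and C8' are set together because the O–C(=O) bridge must span one face of the new ring, which is the cis-1,4 relation of the C8' oxygen and the future isopropenyl carbon. C10' is set by the endo transition state, with formyl under the C4–C5 unit of the diene and methyl toward the lactone bridge; the planar O–C=O bridge has no inward hydrogen to clash with an exo methyl group, so the usual carbonyl-endo preference should hold. The step needs this endo selectivity, and the exo isomer is removed by chromatography. The adduct is racemic, and both enantiomers are used later.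

Step 3
Reactants: 4 racemic dibromo aldehyde
Product: 5 racemic 7-bromo-5-methyl-3-oxo-2-oxabicyclo[2.2.2]oct-7-ene-5-carbaldehyde (same relative configuration)
Conditions: Zn, AcOH, THF, 0 °C → rt
Reagents that add atoms: none
Why: Dissolving-metal reduction of an α-bromo carbonyl compound removes only the bridgehead bromine next to the lactone carbonyl, because the vinylic C–Br bond and the aldehyde are inert to Zn/AcOH; the cage fixes the configuration of the bridgehead.

Step 4
Reactants: 5 racemic bromo aldehyde
Product: 6 racemic 7-bromo-5-methyl-5-vinyl-2-oxabicyclo[2.2.2]oct-7-en-3-one (vinyl syn to C7=C8)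
Conditions: Ph3PCH3Br, KN(SiMe3)2, THF, −78 → 0 °C
Reagents that add atoms: methyltriphenylphosphonium bromide (source of Ph3P=CH2), C[P+](c1ccccc1)(c1ccccc1)c1ccccc1.[Br-]
Why: Wittig methylenation of a non-enolisable neopentyl aldehyde; the ylide reacts with the aldehyde far faster than with the lactone at low temperature, and the bridgehead α-hydrogen cannot be removed (Bredt's rule), so no stereocenter is touched.

Step 5
Reactants: 6 racemic vinyl lactone
Product: 8 racemic 1-(3-bromo-4-hydroxy-6-methyl-6-vinylcyclohex-2-en-1-yl)ethan-1-one with acetyl, hydroxyl and methyl cis, via hydroxy Weinreb amide 7 (not isolated)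
Conditions: MeNH(OMe)·HCl, iPrMgCl, THF, −20 → 0 °C; then MeMgBr, 0 °C; aq. NH4Cl
Reagents that add atoms: N,O-dimethylhydroxylamine hydrochloride, CNOC.Cl (its atoms are in 7 only); methylmagnesium bromide, C[Mg]Br
Why: Aminolysis of the strained lactone by the magnesium amide gives the Weinreb amide and frees the C8 alkoxide, and the chelated tetrahedral adduct of MeMgBr releases the methyl ketone only on work-up, so that C5, now allylic and α to a carbonyl, is never exposed to base.

Step 6
Reactants: 8 racemic methyl ketone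
Product: 9 racemic 2-bromo-5-methyl-4-(prop-1-en-2-yl)-5-vinylcyclohex-2-en-1-ol with hydroxyl, isopropenyl and methyl cis
Conditions: Zn, CH2Br2, TiCl4, THF/CH2Cl2, 0 °C → rt
Reagents that add atoms: dibromomethane, BrCBr
Why: Lombardo–Takai methylenation with the non-basic Zn/CH2Br2/TiCl4 reagent should convert the easily enolised β,γ-unsaturated methyl ketone into the isopropenyl group without epimerisation at C5 or migration of the C6=C7 bond, and it tolerates the free hydroxyl group.

Step 7
Reactants: 9 racemic allylic alcohol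
Product: 10 (1R,4S,5S)-2-bromo-5-methyl-4-(prop-1-en-2-yl)-5-vinylcyclohex-2-en-1-yl acetate; 11 (1S,4R,5R)-2-bromo-5-methyl-4-(prop-1-en-2-yl)-5-vinylcyclohex-2-en-1-ol (the unreacted enantiomer, used in step 18)
Conditions: vinyl acetate, immobilised Burkholderia cepacia lipase (Amano PS), MTBE, 30 °C, to about half conversion; chromatography
Reagents that add atoms: vinyl acetate, C=COC(C)=O
Why: Lipase-catalysed kinetic resolution by irreversible transesterification, a reaction type that works well for 2-halocyclohex-2-enols because the bromovinyl carbon and the ring CH2 differ clearly in size; both enantiomers are used, one for each half.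

Step 8
Reactants: 10 (1R,4S,5S)-acetate
Product: 12 (1R,4S,5S)-2-bromo-5-methyl-4-(prop-1-en-2-yl)-5-vinylcyclohex-2-en-1-ol
Conditions: K2CO3 (cat.), MeOH, 0 °C
Reagents that add atoms: none
Why: Base-catalysed transesterification (Zemplén-type methanolysis) cleaves the acetate; no stereocenter of the substrate is acidic.

Step 9
Reactants: 12 (1R,4S,5S)-bromo alcohol
Product: 13 (1R,4S,5S)-5-methyl-4-(prop-1-en-2-yl)-5-vinylcyclohex-2-en-1-ol
Conditions: Bu3SnH, azobisisobutyronitrile (cat.), PhH, 80 °C
Reagents that add atoms: none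
Why: Radical chain hydrodebromination of the vinylic bromide; the σ-vinyl radical is reduced by the stannane faster than it can reach another alkene, and the C6'=C7' bond stays in place for the next radical step.

Step 10
Reactants: 13 (1R,4S,5S)-allylic alcohol
Product: 14 (1R,4S,5S)-1-(2-bromo-1-ethoxyethoxy)-5-methyl-4-(prop-1-en-2-yl)-5-vinylcyclohex-2-ene (both acetal epimers)
Conditions: NBS, ethyl vinyl ether, CH2Cl2, −40 → 0 °C
Reagents that add atoms: ethyl vinyl ether, C=COCC; N-bromosuccinimide, O=C1CCC(=O)N1Br
Why: Bromoacetalisation (first half of the Ueno–Stork sequence): the electron-rich enol ether is brominated much faster than the three hydrocarbon alkenes, and the C8' hydroxyl group opens the bromonium ion.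

Step 11
Reactants: 14 bromoacetal
Product: 15 2-ethoxy-6-methyl-5-(prop-1-en-2-yl)-6-vinyloctahydro-1-benzofuran, cis-fused, with ring oxygen, isopropenyl and methyl on one face (both acetal epimers)
Conditions: Bu3SnH (slow addition), azobisisobutyronitrile (cat.), PhH, 80 °C
Reagents that add atoms: none
Why: Ueno–Stork 5-exo-trig radical cyclisation; the tether from the C8' oxygen can reach C7' only on the face of that oxygen, so the C7'–C11' bond forms cis to O–C8', and the C6' radical is then reduced by the stannane.

Step 12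
Reactants: 15 bicyclic acetal
Product: 16 6-methyl-5-(prop-1-en-2-yl)-6-vinylhexahydro-1-benzofuran-2(3H)-one (cis-fused, configuration as in 15)
Conditions: CrO3, H2SO4, H2O/acetone, 0 °C
Reagents that add atoms: water, O
Why: Jones oxidation hydrolyses the ethyl acetal to the lactol and oxidises it to the γ-lactone in one operation; the isolated alkenes are inert to chromic acid at 0 °C.

Step 13
Reactants: 16 lactone
Product: 19 6-methyl-3-methylene-5-(prop-1-en-2-yl)-6-vinylhexahydro-1-benzofuran-2(3H)-one, via Mannich base 17 (not isolated), via ammonium iodide 18 (not isolated)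
Conditions: LiN(iPr)2, THF, −78 °C; Me2N=CH2+ I−, −78 °C → rt; then MeI, rt; then aq. NaHCO3
Reagents that add atoms: Eschenmoser's salt, C=[N+](C)C.[I-] (only its CH2 stays); iodomethane, CI (its atoms are in 18 only)
Why: α-Methylenation by the Eschenmoser sequence (Mannich reaction of the lactone enolate, quaternisation, Hofmann-type elimination), the standard route to α-methylene-γ-butyrolactones; C11' becomes trigonal and no stereocenter is affected.

Step 14
Reactants: 20 allyl 2-(diethoxyphosphoryl)acetate
Product: 22 allyl 2-(diethoxyphosphoryl)acrylate, via allyloxy adduct 21 (not isolated)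
Conditions: (CH2O)n, piperidine (cat.), allyl alcohol, 80 °C; then TsOH·H2O (cat.), PhMe, reflux
Reagents that add atoms: paraformaldehyde (as formaldehyde), C=O; allyl alcohol, C=CCO (its atoms are in 21 only)
Why: Knoevenagel condensation with formaldehyde, carried through the alcohol adduct and its acid-catalysed elimination, is the usual preparation of 2-phosphonoacrylates; allyl alcohol as solvent avoids ester exchange.

Step 15
Reactants: 22 allyl 2-(diethoxyphosphoryl)acrylate
Product: 23 allyl 2-(diethoxyphosphoryl)-3-(phenylselanyl)propanoate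
Conditions: PhSeH, Et3N (cat.), CH2Cl2, 0 °C
Reagents that add atoms: benzeneselenol, [SeH]c1ccccc1
Why: Michael addition of the selenol to the doubly activated alkene gives the primary alkyl selenide that serves as radical precursor.

Step 16
Reactants: 19 α-methylene lactone; 23 selenide (in excess)
Product: 24 allyl 2-(diethoxyphosphoryl)-4-[6-methyl-2-oxo-5-(prop-1-en-2-yl)-6-vinyloctahydro-1-benzofuran-3-yl]butanoate, with H on C11' cis to H7' and H8' (both epimers at the phosphonate carbon)
Conditions: Bu3SnH (syringe pump), azobisisobutyronitrile (cat.), PhH, 80 °C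
Reagents that add atoms: none
Why: Giese radical conjugate addition: the nucleophilic primary radical from 23 adds to the methylene carbon C13' of the acrylate-like lactone and leaves the unactivated alkenes alone, and the C11' radical should take hydrogen from the stannane on the convex face, cis to H7' and H8', which places the new chain on the concave face as in the target.

Step 17
Reactants: 24 allyl ester
Product: 25 2-(diethoxyphosphoryl)-4-[6-methyl-2-oxo-5-(prop-1-en-2-yl)-6-vinyloctahydro-1-benzofuran-3-yl]butanoic acid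
Conditions: Pd(PPh3)4 (cat.), morpholine, THF, rt
Reagents that add atoms: none
Why: Allyl ester cleavage through a π-allyl palladium complex (Tsuji–Trost type) with the amine as allyl acceptor is neutral and leaves the lactone, C11' and the alkenes unchanged.

Step 18
Reactants: 11 (1S,4R,5R)-bromo alcohol
Product: 26 (1R,4R,5R)-2-bromo-5-methyl-4-(prop-1-en-2-yl)-5-vinylcyclohex-2-en-1-yl 4-nitrobenzoate
Conditions: 4-nitrobenzoic acid, PPh3, DIAD, THF, 0 °C → rt
Reagents that add atoms: 4-nitrobenzoic acid, OC(=O)c1ccc(cc1)[N+](=O)[O-]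
Why: Mitsunobu esterification displaces the oxyphosphonium group by SN2 and so inverts C8, which brings the oxygen trans to the C10 methyl and C5 isopropenyl groups as the butenolide half requires.

Step 19
Reactants: 26 4-nitrobenzoate
Product: 27 (1R,4R,5R)-2-bromo-5-methyl-4-(prop-1-en-2-yl)-5-vinylcyclohex-2-en-1-ol
Conditions: K2CO3, MeOH, rt
Reagents that add atoms: none
Why: Methanolysis (transesterification) of the activated aryl ester frees the inverted alcohol with retention.

Step 20
Reactants: 27 (1R,4R,5R)-bromo alcohol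
Product: 29 (2R,4R,5R)-2-hydroxy-4-methyl-5-(prop-1-en-2-yl)-4-vinylcyclohexan-1-one, via alkenylboronate 28 (not isolated)
Conditions: B2pin2, Pd(dppf)Cl2 (cat.), KOAc, 1,4-dioxane, 80 °C; then NaBO3·4H2O, THF/H2O, rt
Reagents that add atoms: bis(pinacolato)diboron, CC1(C)OB(OC1(C)C)B1OC(C)(C)C(C)(C)O1 (its atoms are in 28 only); sodium perborate, [Na+].[O-]OB=O
Why: Miyaura borylation of the alkenyl bromide followed by perborate oxidation of the C–B bond gives the enol and from it the C7 ketone; the C8 carbinol keeps its configuration, which is also expected to be the more stable one (equatorial, away from the axial C10 methyl) should any enolisation occur.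

Step 21
Reactants: 29 ketol; 25 phosphono acid
Product: 30 (1R,2R... as in 29) 2-oxocyclohexyl ester of acid 25, i.e. the C8 ester carrying the C7 ketone and the C11 phosphonate (both epimers at C11)
Conditions: DCC, 4-(dimethylamino)pyridine (cat.), CH2Cl2, 0 °C → rt
Reagents that add atoms: none
Why: Steglich esterification joins the two halves through the C8–O bond with retention at C8; the phosphonate carbon later becomes trigonal, so its configuration is of no consequence.

Step 22
Reactants: 30 keto phosphonate ester
Product: 31 CNP0332736.1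
Conditions: LiCl, iPr2NEt, MeCN, rt
Reagents that add atoms: none
Why: Intramolecular Horner–Wadsworth–Emmons olefination under Masamune–Roush conditions closes ring B by attack of the phosphonate carbanion C11 on the C7 ketone, the known route to fused α-alkyl butenolides from 2-acyloxycyclohexanones; the amine base is too weak to remove H–C11' or H–C8.

**Compound list**

1 | coumalic acid | O=C(O)C1=COC(=O)C=C1 | starting material
2 | 3,5-dibromo-2H-pyran-2-one | O=C1OC=C(Br)C=C1Br | intermediate
3 | methacrolein | CC(=C)C=O | starting material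
4 | 4,7-dibromo-5-methyl-3-oxo-2-oxabicyclo[2.2.2]oct-7-ene-5-carbaldehyde, formyl syn to C7=C8; racemate, enantiomer drawn leads to the saturated half | O=C[C@]1(C)C[C@H]2OC(=O)[C@]1(Br)C=C2Br | intermediate
5 | 7-bromo-5-methyl-3-oxo-2-oxabicyclo[2.2.2]oct-7-ene-5-carbaldehyde; racemate | O=C[C@]1(C)C[C@H]2OC(=O)[C@@H]1C=C2Br | intermediate
6 | 7-bromo-5-methyl-5-vinyl-2-oxabicyclo[2.2.2]oct-7-en-3-one; racemate | C=C[C@]1(C)C[C@H]2OC(=O)[C@@H]1C=C2Br | intermediate
7 | 3-bromo-4-hydroxy-N-methoxy-N,6-dimethyl-6-vinylcyclohex-2-ene-1-carboxamide, all-cis amide, OH and methyl; racemate, formed as magnesium alkoxide, not isolated | C=C[C@]1(C)C[C@@H](O)C(Br)=C[C@H]1C(=O)N(C)OC | intermediate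
8 | 1-(3-bromo-4-hydroxy-6-methyl-6-vinylcyclohex-2-en-1-yl)ethan-1-one; racemate | C=C[C@]1(C)C[C@@H](O)C(Br)=C[C@H]1C(C)=O | intermediate
9 | 2-bromo-5-methyl-4-(prop-1-en-2-yl)-5-vinylcyclohex-2-en-1-ol; racemate | C=C[C@]1(C)C[C@@H](O)C(Br)=C[C@H]1C(C)=C | intermediate
10 | (1R,4S,5S)-2-bromo-5-methyl-4-(prop-1-en-2-yl)-5-vinylcyclohex-2-en-1-yl acetate | C=C[C@]1(C)C[C@@H](OC(C)=O)C(Br)=C[C@H]1C(C)=C | intermediate
11 | (1S,4R,5R)-2-bromo-5-methyl-4-(prop-1-en-2-yl)-5-vinylcyclohex-2-en-1-ol | C=C[C@@]1(C)C[C@H](O)C(Br)=C[C@@H]1C(C)=C | intermediate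
12 | (1R,4S,5S)-2-bromo-5-methyl-4-(prop-1-en-2-yl)-5-vinylcyclohex-2-en-1-ol | C=C[C@]1(C)C[C@@H](O)C(Br)=C[C@H]1C(C)=C | intermediate
13 | (1R,4S,5S)-5-methyl-4-(prop-1-en-2-yl)-5-vinylcyclohex-2-en-1-ol | C=C[C@]1(C)C[C@@H](O)C=C[C@H]1C(C)=C | intermediate
14 | (1R,4S,5S)-1-(2-bromo-1-ethoxyethoxy)-5-methyl-4-(prop-1-en-2-yl)-5-vinylcyclohex-2-ene | C=C[C@]1(C)C[C@@H](OC(CBr)OCC)C=C[C@H]1C(C)=C | intermediate
15 | 2-ethoxy-6-methyl-5-(prop-1-en-2-yl)-6-vinyloctahydro-1-benzofuran, cis-fused | C=C[C@]1(C)C[C@H]2OC(OCC)C[C@H]2C[C@H]1C(C)=C | intermediate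
16 | 6-methyl-5-(prop-1-en-2-yl)-6-vinylhexahydro-1-benzofuran-2(3H)-one, cis-fused | C=C[C@]1(C)C[C@H]2OC(=O)C[C@H]2C[C@H]1C(C)=C | intermediate
17 | 3-[(dimethylamino)methyl] derivative of 16 (not isolated) | C=C[C@]1(C)C[C@H]2OC(=O)C(CN(C)C)[C@H]2C[C@H]1C(C)=C | intermediate
18 | trimethylammonium iodide of 17 (not isolated) | C=C[C@]1(C)C[C@H]2OC(=O)C(C[N+](C)(C)C)[C@H]2C[C@H]1C(C)=C.[I-] | intermediate
19 | 6-methyl-3-methylene-5-(prop-1-en-2-yl)-6-vinylhexahydro-1-benzofuran-2(3H)-one | C=C[C@]1(C)C[C@H]2OC(=O)C(=C)[C@H]2C[C@H]1C(C)=C | intermediate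
20 | allyl 2-(diethoxyphosphoryl)acetate | C=CCOC(=O)CP(=O)(OCC)OCC | starting material
21 | allyl 3-(allyloxy)-2-(diethoxyphosphoryl)propanoate (not isolated) | C=CCOCC(C(=O)OCC=C)P(=O)(OCC)OCC | intermediate
22 | allyl 2-(diethoxyphosphoryl)acrylate | C=CCOC(=O)C(=C)P(=O)(OCC)OCC | intermediate
23 | allyl 2-(diethoxyphosphoryl)-3-(phenylselanyl)propanoate | C=CCOC(=O)C(C[Se]c1ccccc1)P(=O)(OCC)OCC | intermediate
24 | allyl 2-(diethoxyphosphoryl)-4-[6-methyl-2-oxo-5-(prop-1-en-2-yl)-6-vinyloctahydro-1-benzofuran-3-yl]butanoate | C=CCOC(=O)C(CC[C@@H]1C(=O)O[C@@H]2C[C@@](C)(C=C)[C@H](C(=C)C)C[C@H]12)P(=O)(OCC)OCC | intermediate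
25 | 2-(diethoxyphosphoryl)-4-[6-methyl-2-oxo-5-(prop-1-en-2-yl)-6-vinyloctahydro-1-benzofuran-3-yl]butanoic acid | OC(=O)C(CC[C@@H]1C(=O)O[C@@H]2C[C@@](C)(C=C)[C@H](C(=C)C)C[C@H]12)P(=O)(OCC)OCC | intermediate
26 | (1R,4R,5R)-2-bromo-5-methyl-4-(prop-1-en-2-yl)-5-vinylcyclohex-2-en-1-yl 4-nitrobenzoate | C=C[C@@]1(C)C[C@@H](OC(=O)c2ccc(cc2)[N+](=O)[O-])C(Br)=C[C@@H]1C(C)=C | intermediate
27 | (1R,4R,5R)-2-bromo-5-methyl-4-(prop-1-en-2-yl)-5-vinylcyclohex-2-en-1-ol | C=C[C@@]1(C)C[C@@H](O)C(Br)=C[C@@H]1C(C)=C | intermediate
28 | (1R,4R,5R)-5-methyl-4-(prop-1-en-2-yl)-2-(4,4,5,5-tetramethyl-1,3,2-dioxaborolan-2-yl)-5-vinylcyclohex-2-en-1-ol (not isolated) | C=C[C@@]1(C)C[C@@H](O)C(B2OC(C)(C)C(C)(C)O2)=C[C@@H]1C(C)=C | intermediate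
29 | (2R,4R,5R)-2-hydroxy-4-methyl-5-(prop-1-en-2-yl)-4-vinylcyclohexan-1-one | C=C[C@@]1(C)C[C@@H](O)C(=O)C[C@@H]1C(C)=C | intermediate
30 | (1R,5R,6R... as in 29) 5-methyl-2-oxo-4-(prop-1-en-2-yl)-5-vinylcyclohexyl ester of acid 25 | C=C[C@@]1(C)C[C@@H](OC(=O)C(CC[C@@H]2C(=O)O[C@@H]3C[C@@](C)(C=C)[C@H](C(=C)C)C[C@H]23)P(=O)(OCC)OCC)C(=O)C[C@@H]1C(C)=C | intermediate
31 | CNP0332736.1: 3-{2-[saturated lactone-3-yl]ethyl}-6-methyl-5-(prop-1-en-2-yl)-6-vinyl-5,6,7,7a-tetrahydro-1-benzofuran-2(4H)-one | C=C[C@@]1(C)C[C@H]2OC(=O)C(CC[C@@H]3C(=O)O[C@@H]4C[C@@](C)(C=C)[C@H](C(=C)C)C[C@H]34)=C2C[C@@H]1C(=C)C | target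

**Step count and risks**

Total step count: 22. Longest linear sequence: 17 steps (steps 1–13, 16, 17, 21, 22).

Steps most likely to fail:

1. Step 2. The formyl group of an α-substituted enal may prefer the exo position, which would set C10' the wrong way round. Fallback: the dienophile is exchanged for one whose formyl group can become the methyl group and whose second α-substituent can become the formyl group. It sets out from 2. Commercial 2-methylenepropane-1,3-diol is monosilylated (NaH, t-BuMe2SiCl) to 2-(silyloxymethyl)prop-2-en-1-ol F1 and oxidised with MnO2 to 2-(silyloxymethyl)prop-2-enal F2. Cycloaddition of F2 with 2 under the conditions of step 2 should then give, in the feared exo-formyl sense, the adduct F3 with formyl toward the lactone bridge and silyloxymethyl over the C7=C8 bridge. The exo formyl group is reduced to methyl through the tosylhydrazone F4 (TsNHNH2; then catecholborane and NaOAc), giving the methyl compound F5. HF·pyridine frees the primary alcohol F6, and Dess–Martin oxidation comes back to the route at 4.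

2. Step 16. The stannane may reduce the radical from 23 before it adds to 19, or hydrogen transfer to the C11' radical may show poor facial selectivity. Fallback (polar instead of radical): it sets out from 19. Copper-catalysed conjugate addition of (iPrO)Me2SiCH2MgCl (CuI cat., Me3SiCl, THF, −78 °C) and protonation of the silyl ketene acetal at low temperature from the convex face gives the silane F7. Tamao oxidation (H2O2, KF, KHCO3, THF/MeOH) gives the primary alcohol F8, and I2/PPh3/imidazole gives the iodide F9. F9 alkylates the sodium salt of 20 (NaH, DMF) and comes back to the route at 24.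

3. Step 7. The enzyme may discriminate the enantiomers of 9 poorly, since both groups flanking the carbinol carry bulk further out. Fallback (covalent resolution): it sets out from 9. Esterification with (S)-2-methoxy-2-phenylacetic acid (DCC, 4-(dimethylamino)pyridine) gives the diastereomeric esters F10 (from the 1R alcohol) and F11 (from the 1S alcohol), which are separated by chromatography. Methanolysis (K2CO3, MeOH) of F10 comes back to the route at 12 and that of F11 at 11.

**Further compounds**

F1 | step 2 | 2-{[tert-butyl(dimethyl)silyl]oxymethyl}prop-2-en-1-ol | C=C(CO)CO[Si](C)(C)C(C)(C)C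
F2 | step 2 | 2-{[tert-butyl(dimethyl)silyl]oxymethyl}prop-2-enal | C=C(C=O)CO[Si](C)(C)C(C)(C)C
F3 | step 2 | racemic 4,7-dibromo-5-{[tert-butyl(dimethyl)silyl]oxymethyl}-3-oxo-2-oxabicyclo[2.2.2]oct-7-ene-5-carbaldehyde, formyl syn to the lactone bridge | O=C[C@@]1(CO[Si](C)(C)C(C)(C)C)C[C@H]2OC(=O)[C@]1(Br)C=C2Br
F4 | step 2 | tosylhydrazone of F3 | Cc1ccc(cc1)S(=O)(=O)NN=C[C@@]1(CO[Si](C)(C)C(C)(C)C)C[C@H]2OC(=O)[C@]1(Br)C=C2Br
F5 | step 2 | racemic 4,7-dibromo-5-{[tert-butyl(dimethyl)silyl]oxymethyl}-5-methyl-2-oxabicyclo[2.2.2]oct-7-en-3-one | C[C@@]1(CO[Si](C)(C)C(C)(C)C)C[C@H]2OC(=O)[C@]1(Br)C=C2Br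
F6 | step 2 | racemic 4,7-dibromo-5-(hydroxymethyl)-5-methyl-2-oxabicyclo[2.2.2]oct-7-en-3-one, hydroxymethyl syn to C7=C8 | C[C@@]1(CO)C[C@H]2OC(=O)[C@]1(Br)C=C2Br
F7 | step 16 | 3-{2-[isopropoxy(dimethyl)silyl]ethyl}-6-methyl-5-(prop-1-en-2-yl)-6-vinylhexahydro-1-benzofuran-2(3H)-one | CC(C)O[Si](C)(C)CC[C@@H]1C(=O)O[C@@H]2C[C@@](C)(C=C)[C@H](C(=C)C)C[C@H]12
F8 | step 16 | 3-(2-hydroxyethyl)-6-methyl-5-(prop-1-en-2-yl)-6-vinylhexahydro-1-benzofuran-2(3H)-one | OCC[C@@H]1C(=O)O[C@@H]2C[C@@](C)(C=C)[C@H](C(=C)C)C[C@H]12
F9 | step 16 | 3-(2-iodoethyl)-6-methyl-5-(prop-1-en-2-yl)-6-vinylhexahydro-1-benzofuran-2(3H)-one | ICC[C@@H]1C(=O)O[C@@H]2C[C@@](C)(C=C)[C@H](C(=C)C)C[C@H]12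
F10 | step 7 | (1R,4S,5S)-2-bromo-5-methyl-4-(prop-1-en-2-yl)-5-vinylcyclohex-2-en-1-yl (S)-2-methoxy-2-phenylacetate | C=C[C@]1(C)C[C@@H](OC(=O)[C@@H](OC)c2ccccc2)C(Br)=C[C@H]1C(C)=C
F11 | step 7 | (1S,4R,5R)-2-bromo-5-methyl-4-(prop-1-en-2-yl)-5-vinylcyclohex-2-en-1-yl (S)-2-methoxy-2-phenylacetate | C=C[C@@]1(C)C[C@H](OC(=O)[C@@H](OC)c2ccccc2)C(Br)=C[C@@H]1C(C)=C
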